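**Plan**

- Retrosynthesis: both phenols are masked as TIPS ethers and the hydrogens at C2 and C3 are removed. This leads back to an isoflavone, whose ring C is cut at C4–C4a and at O1–C2.
- Enabling feature: the C4 carbonyl sits on C4a of ring A, the ortho neighbour of C8a, which carries O1. This is an ortho-acylphenol, the outcome of an O-to-C acyl shift, and C2 is the β-carbon of the C4 enone. The whole C2–C3–C4 unit can therefore first hang on O1 as a 3-methoxyacrylate ester, with an iodine marking C4a.
- Further cuts: the O1–C4 ester bond (Steglich), C3–C1' (Negishi coupling with an α-iodo-β-methoxyacrylate), and C5'–CMe2 (aromatic Claisen rearrangement of a prenyl ether).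
- Forward order: ring B is dressed (steps 1–5), joined to the three-carbon unit (step 7) and tethered to ring A through the ester (step 10). Ring C, the only ring that is built, closes in step 11.
- Stereochemistry: C3 is set in step 12 by transfer hydrogenation with RuCl(p-cymene)[(R,R)-TsDPEN] under dynamic kinetic resolution, giving the (3R,4R)-cis-alcohol. Oxidation then deletes C4, and base-free desilylation keeps 3R.

Key step: step 11

Assumption: the stereocentre in the target is C3 with R configuration (C4 > C2 > C1' > H), and the (R,R)-catalyst is assigned from its usual sense of induction with aryl ketones, under which chroman-4-ones give the 4R alcohol.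

**Step 1**
Reactants: 1 2-methoxyresorcinol; 2 prenyl bromide (1-bromo-3-methylbut-2-ene)
Product: 3 2-methoxy-3-(3-methylbut-2-enyloxy)phenol
Conditions: K2CO3 (1 equiv), 2 (0.9 equiv), acetone, reflux
Reagents that add atoms: none
Why: Williamson etherification of a symmetrical diol, so only the degree of alkylation needs control, which a slight deficit of bromide and recovery of unreacted 1 should provide.

**Step 2**
Reactants: 3 2-methoxy-3-(3-methylbut-2-enyloxy)phenol
Product: 4 triisopropyl[2-methoxy-3-(3-methylbut-2-enyloxy)phenoxy]silane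
Conditions: TIPSCl, imidazole, DMF, rt
Reagents that add atoms: chlorotriisopropylsilane CC(C)[Si](Cl)(C(C)C)C(C)C
Why: Imidazole-promoted silylation of the one remaining phenol gives an ether that tolerates the heat, organometallics and oxidant ahead and can be removed at the end by fluoride without base.

**Step 3**
Reactants: 4 triisopropyl[2-methoxy-3-(3-methylbut-2-enyloxy)phenoxy]silane
Product: 6 2-methoxy-6-(2-methylbut-3-en-2-yl)-3-(triisopropylsilyloxy)phenol, via ortho-dienone 5 (not isolated)
Conditions: PhNEt2, 200 °C, sealed tube, short heating time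
Reagents that add atoms: none
Why: In this aromatic Claisen rearrangement the [3,3] shift inverts the prenyl unit and delivers it as the 1,1-dimethylallyl group to the only hydrogen-bearing ortho carbon, dienone 5 then tautomerises to the phenol, and the amine solvent suppresses acid-induced cyclisation.

**Step 4**
Reactants: 6 2-methoxy-6-(2-methylbut-3-en-2-yl)-3-(triisopropylsilyloxy)phenol
Product: 7 [2,3-dimethoxy-4-(2-methylbut-3-en-2-yl)phenoxy]triisopropylsilane
Conditions: NaH, MeI, THF/DMF, 0 °C → rt
Reagents that add atoms: iodomethane CI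
Why: Williamson O-methylation of the irreversibly formed, hindered sodium phenoxide under anhydrous conditions should leave the aryl silyl ether untouched.

**Step 5**
Reactants: 7 [2,3-dimethoxy-4-(2-methylbut-3-en-2-yl)phenoxy]triisopropylsilane
Product: 8 [6-iodo-2,3-dimethoxy-4-(2-methylbut-3-en-2-yl)phenoxy]triisopropylsilane
Conditions: NIS, CF3CO2H (cat.), MeCN, 0 °C
Reagents that add atoms: N-iodosuccinimide O=C1CCC(=O)N1I
Why: In this electrophilic aromatic iodination, one free ring position is ortho to the silyloxy and para to the 4'-methoxy group while the other is meta to both and flanked by the tert-alkyl group, and the activated arene should outrun the monosubstituted neopentyl-type alkene.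

**Step 6**
Reactants: 9 methyl (E)-3-methoxyacrylate
Product: 11 methyl (Z)-2-iodo-3-methoxyacrylate, via iodoacetate adduct 10 (not isolated)
Conditions: NIS, AcOH, CH2Cl2, rt; then Et3N, rt
Reagents that add atoms: N-iodosuccinimide O=C1CCC(=O)N1I
Why: Iodoacetoxylation of the push–pull alkene followed by amine-induced elimination of acetic acid is the established way to this (Z)-α-iodo-β-methoxyacrylate.

**Step 7**
Reactants: 8 [6-iodo-2,3-dimethoxy-4-(2-methylbut-3-en-2-yl)phenoxy]triisopropylsilane; 11 methyl (Z)-2-iodo-3-methoxyacrylate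
Product: 14 methyl (E)-2-[3,4-dimethoxy-5-(2-methylbut-3-en-2-yl)-2-(triisopropylsilyloxy)phenyl]-3-methoxyacrylate, via ring B arylmagnesium chloride 12 (not isolated), via ring B arylzinc chloride 13 (not isolated)
Conditions: i-PrMgCl·LiCl, THF, 0 °C → rt; ZnCl2; then 11, Pd2(dba)3 (cat.), SPhos (cat.), rt → 50 °C
Reagents that add atoms: none
Why: Iodine–magnesium exchange, transmetalation to zinc and Negishi coupling, in which zerovalent palladium inserts into the vinyl carbon–iodine bond and couples with retention (Z-iodide to E-arylacrylate by priority change only), while magnesium instead of lithium avoids O-to-C silyl migration next to the TIPS ether.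

**Step 8**
Reactants: 14 methyl (E)-2-[3,4-dimethoxy-5-(2-methylbut-3-en-2-yl)-2-(triisopropylsilyloxy)phenyl]-3-methoxyacrylate
Product: 16 (E)-2-[3,4-dimethoxy-5-(2-methylbut-3-en-2-yl)-2-(triisopropylsilyloxy)phenyl]-3-methoxyacrylic acid, via trimethylstannyl ester 15 (not isolated)
Conditions: Me3SnOH, ClCH2CH2Cl, 80 °C; then 0.5 M HCl wash
Reagents that add atoms: trimethyltin hydroxide (Me3SnOH) C[Sn](C)(C)O
Why: Me3SnOH-mediated methyl ester cleavage is chosen because aqueous hydroxide would endanger the aryl silyl ether and the β-methoxy group.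

**Step 9**
Reactants: 17 4-iodoresorcinol
Product: 18 2-iodo-5-(triisopropylsilyloxy)phenol
Conditions: TIPSCl (1 equiv), imidazole, CH2Cl2, 0 °C
Reagents that add atoms: chlorotriisopropylsilane CC(C)[Si](Cl)(C(C)C)C(C)C
Why: In this sterically governed monosilylation the bulky chlorosilane should take the hydroxyl para to iodine and leave the one flanked by iodine free.

**Step 10**
Reactants: 16 (E)-2-[3,4-dimethoxy-5-(2-methylbut-3-en-2-yl)-2-(triisopropylsilyloxy)phenyl]-3-methoxyacrylic acid; 18 2-iodo-5-(triisopropylsilyloxy)phenol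
Product: 19 2-iodo-5-(triisopropylsilyloxy)phenyl (E)-2-[3,4-dimethoxy-5-(2-methylbut-3-en-2-yl)-2-(triisopropylsilyloxy)phenyl]-3-methoxyacrylate
Conditions: N,N'-diisopropylcarbodiimide, DMAP (cat.), CH2Cl2, 0 °C → rt
Reagents that add atoms: none
Why: In this Steglich esterification DMAP carries the acyl group to the hindered ortho-iodophenol under neutral conditions that preserve the alkene geometry and both silyl ethers.

**Step 11**
Reactants: 19 2-iodo-5-(triisopropylsilyloxy)phenyl (E)-2-[3,4-dimethoxy-5-(2-methylbut-3-en-2-yl)-2-(triisopropylsilyloxy)phenyl]-3-methoxyacrylate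
Product: 22 3-[3,4-dimethoxy-5-(2-methylbut-3-en-2-yl)-2-(triisopropylsilyloxy)phenyl]-7-(triisopropylsilyloxy)-4H-chromen-4-one, via arylmagnesium ester 20 (not isolated), via chloromagnesium acylphenoxide 21 (not isolated)
Conditions: i-PrMgCl·LiCl (1.1 equiv), THF (0.02 M), −40 °C; → rt → 40 °C; then 1 M HCl, rt
Reagents that add atoms: none
Why: Proposed new method: iodine–magnesium exchange at C4a gives arylmagnesium 20, whose carbanion adds to the ester carbonyl hanging on the adjacent oxygen (transient four-membered alkoxide), and collapse with O1 as the leaving group shifts the acyl group from O1 to C4a, forming C4–C4a and the chelated phenoxide 21. On warming, O1 adds to C2, the β-carbon of the enone just created, in a 6-endo-trig oxa-Michael closure and methoxide leaves, forming O1–C2 and ring C as an aromatic 4-pyranone, while the acid quench sends any uncyclised phenol down the same path. The closest known reaction types are the anionic Fries-type acyl shift triggered by halogen–metal exchange in ortho-haloaryl esters and the addition–elimination closure of 2-hydroxyaryl β-alkoxy or β-amino enones to chromones; their union in one flask on a 2-aryl-3-methoxyacrylate is the untested part. No stereocentre is created, and the alkene geometry of 19 does not matter for closure because hydrogen and methoxy at C2 both stay outside the forming ring. The selectivity needed is exchange at iodine ahead of attack of i-PrMgCl on the carbonyl or on C2, which is secured by the inductively activating ortho-acyloxy group, the low temperature and the hindered, vinylogous-carbonate character of the ester; high dilution favours the intramolecular shift over acyl transfer between molecules. Since C3 is fully substituted the ester can neither be deprotonated nor fragment to a ketene, and the site of acylation on ring A is dictated by the position of the iodine alone.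

**Step 12**
Reactants: 22 3-[3,4-dimethoxy-5-(2-methylbut-3-en-2-yl)-2-(triisopropylsilyloxy)phenyl]-7-(triisopropylsilyloxy)-4H-chromen-4-one
Product: 24 (3R,4R)-3-[3,4-dimethoxy-5-(2-methylbut-3-en-2-yl)-2-(triisopropylsilyloxy)phenyl]-7-(triisopropylsilyloxy)chroman-4-ol (cis), via racemic isoflavanone 23 (not isolated)
Conditions: RuCl(p-cymene)[(R,R)-TsDPEN] (5 mol %), HCO2H, Et3N, EtOAc, 40 °C
Reagents that add atoms: none
Why: In this Noyori–Ikariya asymmetric transfer hydrogenation of an isoflavone the ruthenium hydride first reduces C2=C3 to isoflavanone 23, which racemises through its enol under Et3N, and the (R,R)-catalyst then reduces only the 3R ketone from the face anti to the aryl group (dynamic kinetic resolution), setting C3 as R and C4 as R in a cis relation while the isolated vinyl group stays inert.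

**Step 13**
Reactants: 24 (3R,4R)-cis-isoflavan-4-ol bis-TIPS ether
Product: 25 (3R)-3-[3,4-dimethoxy-5-(2-methylbut-3-en-2-yl)-2-(triisopropylsilyloxy)phenyl]-7-(triisopropylsilyloxy)chroman-4-one
Conditions: Dess–Martin periodinane, CH2Cl2, 0 °C → rt
Reagents that add atoms: none
Why: Dess–Martin oxidation under neutral to weakly acidic conditions removes the auxiliary C4 stereocentre and restores the ketone without enolising C3.

**Step 14**
Reactants: 25 (3R)-7,2'-bis-O-TIPS pervilleanone
Product: 26 pervilleanone, (3R)-7-hydroxy-3-[2-hydroxy-3,4-dimethoxy-5-(2-methylbut-3-en-2-yl)phenyl]chroman-4-one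
Conditions: HF·pyridine, pyridine, THF, 0 °C → rt; pH 7 buffer work-up
Reagents that add atoms: none
Why: Fluoride cleaves both aryl silyl ethers in a weakly acidic medium in which the C3 hydrogen next to the ketone should not exchange, so the 3R configuration is carried into the target.

**Compound list**

1 | 2-methoxyresorcinol | COc1c(O)cccc1O | starting material
2 | prenyl bromide | CC(C)=CCBr | starting material
3 | 2-methoxy-3-(3-methylbut-2-enyloxy)phenol | COc1c(O)cccc1OCC=C(C)C | intermediate
4 | triisopropyl[2-methoxy-3-(3-methylbut-2-enyloxy)phenoxy]silane | COc1c(O[Si](C(C)C)(C(C)C)C(C)C)cccc1OCC=C(C)C | intermediate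
5 | 2-methoxy-6-(2-methylbut-3-en-2-yl)-3-(triisopropylsilyloxy)cyclohexa-2,4-dien-1-one (racemic, not isolated) | C=CC(C)(C)C1C=CC(O[Si](C(C)C)(C(C)C)C(C)C)=C(OC)C1=O | intermediate
6 | 2-methoxy-6-(2-methylbut-3-en-2-yl)-3-(triisopropylsilyloxy)phenol | C=CC(C)(C)c1ccc(O[Si](C(C)C)(C(C)C)C(C)C)c(OC)c1O | intermediate
7 | [2,3-dimethoxy-4-(2-methylbut-3-en-2-yl)phenoxy]triisopropylsilane | C=CC(C)(C)c1ccc(O[Si](C(C)C)(C(C)C)C(C)C)c(OC)c1OC | intermediate
8 | [6-iodo-2,3-dimethoxy-4-(2-methylbut-3-en-2-yl)phenoxy]triisopropylsilane | C=CC(C)(C)c1cc(I)c(O[Si](C(C)C)(C(C)C)C(C)C)c(OC)c1OC | intermediate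
9 | methyl (E)-3-methoxyacrylate | CO/C=C/C(=O)OC | starting material
10 | methyl 3-acetoxy-2-iodo-3-methoxypropanoate (diastereomer mixture, not isolated) | COC(OC(C)=O)C(I)C(=O)OC | intermediate
11 | methyl (Z)-2-iodo-3-methoxyacrylate | CO/C=C(\I)C(=O)OC | intermediate
12 | [3,4-dimethoxy-5-(2-methylbut-3-en-2-yl)-2-(triisopropylsilyloxy)phenyl]magnesium chloride (not isolated) | C=CC(C)(C)c1cc([Mg]Cl)c(O[Si](C(C)C)(C(C)C)C(C)C)c(OC)c1OC | intermediate
13 | [3,4-dimethoxy-5-(2-methylbut-3-en-2-yl)-2-(triisopropylsilyloxy)phenyl]zinc chloride (not isolated) | C=CC(C)(C)c1cc([Zn]Cl)c(O[Si](C(C)C)(C(C)C)C(C)C)c(OC)c1OC | intermediate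
14 | methyl (E)-2-[3,4-dimethoxy-5-(2-methylbut-3-en-2-yl)-2-(triisopropylsilyloxy)phenyl]-3-methoxyacrylate | CO/C=C(\c1cc(C(C)(C)C=C)c(OC)c(OC)c1O[Si](C(C)C)(C(C)C)C(C)C)C(=O)OC | intermediate
15 | trimethylstannyl ester of acid 16 (not isolated) | CO/C=C(\c1cc(C(C)(C)C=C)c(OC)c(OC)c1O[Si](C(C)C)(C(C)C)C(C)C)C(=O)O[Sn](C)(C)C | intermediate
16 | (E)-2-[3,4-dimethoxy-5-(2-methylbut-3-en-2-yl)-2-(triisopropylsilyloxy)phenyl]-3-methoxyacrylic acid | CO/C=C(\c1cc(C(C)(C)C=C)c(OC)c(OC)c1O[Si](C(C)C)(C(C)C)C(C)C)C(=O)O | intermediate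
17 | 4-iodoresorcinol | Oc1ccc(I)c(O)c1 | starting material
18 | 2-iodo-5-(triisopropylsilyloxy)phenol | Oc1cc(O[Si](C(C)C)(C(C)C)C(C)C)ccc1I | intermediate
19 | 2-iodo-5-(triisopropylsilyloxy)phenyl (E)-2-[3,4-dimethoxy-5-(2-methylbut-3-en-2-yl)-2-(triisopropylsilyloxy)phenyl]-3-methoxyacrylate | CO/C=C(\c1cc(C(C)(C)C=C)c(OC)c(OC)c1O[Si](C(C)C)(C(C)C)C(C)C)C(=O)Oc1cc(O[Si](C(C)C)(C(C)C)C(C)C)ccc1I | intermediate
20 | arylmagnesium chloride from 19, magnesium at C4a (not isolated) | CO/C=C(\c1cc(C(C)(C)C=C)c(OC)c(OC)c1O[Si](C(C)C)(C(C)C)C(C)C)C(=O)Oc1cc(O[Si](C(C)C)(C(C)C)C(C)C)ccc1[Mg]Cl | intermediate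
21 | chloromagnesium phenoxide of (E)-1-[2-hydroxy-4-(triisopropylsilyloxy)phenyl]-2-(ring B aryl)-3-methoxyprop-2-en-1-one (not isolated) | CO/C=C(\c1cc(C(C)(C)C=C)c(OC)c(OC)c1O[Si](C(C)C)(C(C)C)C(C)C)C(=O)c1ccc(O[Si](C(C)C)(C(C)C)C(C)C)cc1O[Mg]Cl | intermediate
22 | 7,2'-bis-O-TIPS dehydropervilleanone (isoflavone) | C=CC(C)(C)c1cc(-c2coc3cc(O[Si](C(C)C)(C(C)C)C(C)C)ccc3c2=O)c(O[Si](C(C)C)(C(C)C)C(C)C)c(OC)c1OC | intermediate
23 | racemic 7,2'-bis-O-TIPS isoflavanone (not isolated) | C=CC(C)(C)c1cc(C2COc3cc(O[Si](C(C)C)(C(C)C)C(C)C)ccc3C2=O)c(O[Si](C(C)C)(C(C)C)C(C)C)c(OC)c1OC | intermediate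
24 | (3R,4R)-cis-7,2'-bis-O-TIPS isoflavan-4-ol | C=CC(C)(C)c1cc([C@@H]2COc3cc(O[Si](C(C)C)(C(C)C)C(C)C)ccc3[C@@H]2O)c(O[Si](C(C)C)(C(C)C)C(C)C)c(OC)c1OC | intermediate
25 | (3R)-7,2'-bis-O-TIPS pervilleanone | C=CC(C)(C)c1cc([C@@H]2COc3cc(O[Si](C(C)C)(C(C)C)C(C)C)ccc3C2=O)c(O[Si](C(C)C)(C(C)C)C(C)C)c(OC)c1OC | intermediate
26 | pervilleanone, (3R) | C=CC(C)(C)c1cc([C@@H]2COc3cc(O)ccc3C2=O)c(O)c(OC)c1OC | target

**Step count**

- Total steps: 14.
- Longest linear sequence: 12 (steps 1–5, 7, 8, 10–14).

**Steps most likely to fail**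

1. Step 11.
   - What may go wrong: the alkylmagnesium may attack the ester carbonyl or C2 before exchange is complete. The acyl group may pass between two molecules instead of within one. A slow acyl shift may leave the arylmagnesium to be protonated.
   - Fallback idea (known chemistry): ring C is built on ring A alone and ring B is attached last.
   - Route: commercial 2',4'-dihydroxyacetophenone F1 is silylated at its non-chelated hydroxyl (TIPSCl, imidazole) to 1-[2-hydroxy-4-(triisopropylsilyloxy)phenyl]ethanone F2. Condensation with DMF dimethyl acetal gives (E)-3-(dimethylamino)-1-[2-hydroxy-4-(triisopropylsilyloxy)phenyl]prop-2-en-1-one F3, and I2 closes it to 3-iodo-7-(triisopropylsilyloxy)-4H-chromen-4-one F4. Arylzinc 13, generated from 8 through 12 as in step 7, is then joined to F4 by Negishi coupling (Pd2(dba)3, SPhos).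
   - This path sets out from 8 and comes back to the route at 22.

2. Step 3.
   - What may go wrong: the allyl unit may migrate through the methoxy-bearing ortho carbon and on to the para position by a Cope shift. The ether may cleave thermally. The freed phenol may trigger a further hydrogen-shift rearrangement or cyclise onto the new vinyl group.
   - Fallback idea: the quaternary carbon is built by enolate arylation, with no sigmatropic step.
   - Route: monomethylation of 1 (MeI, K2CO3) gives 2,3-dimethoxyphenol F5, and silylation gives (2,3-dimethoxyphenoxy)triisopropylsilane F6. Methoxy-directed ortho-lithiation (n-BuLi, TMEDA) gives [2,3-dimethoxy-4-(triisopropylsilyloxy)phenyl]lithium F7, and 1,2-dibromoethane converts it into (4-bromo-2,3-dimethoxyphenoxy)triisopropylsilane F8. α-Arylation of methyl isobutyrate (LiNCy2, Pd2(dba)3, P(t-Bu)3) gives methyl 2-[2,3-dimethoxy-4-(triisopropylsilyloxy)phenyl]-2-methylpropanoate F9. Reduction with i-Bu2AlH at −78 °C gives 2-[2,3-dimethoxy-4-(triisopropylsilyloxy)phenyl]-2-methylpropanal F10, and Wittig methylenation (Ph3PCH3Br, KOt-Bu) installs the vinyl group.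
   - This path sets out from 1 and comes back at 7.

3. Step 12.
   - What may go wrong: the conjugate hydride transfer may stall next to the crowded 2'-silyloxyaryl group, or the catalyst may discriminate poorly between the two interconverting ketone enantiomers.
   - Fallback idea: C3 is set by enantioselective protonation instead of hydride transfer.
   - Route: LiBH(s-Bu)3 adds hydride to C2 of 22 at −78 °C to give the lithium 2H-chromen-4-olate F11, which allyl chloroformate traps on oxygen as the allyl 2H-chromen-4-yl carbonate F12. Pd(OAc)2 with a t-Bu-PHOX ligand and formic acid then effects decarboxylative asymmetric protonation, the ligand antipode being chosen for the 3R series.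
   - This path sets out from 22 and comes back at 25, bypassing 24.

**Further compounds**

F1 | step 11 | 2',4'-dihydroxyacetophenone (commercial) | CC(=O)c1ccc(O)cc1O
F2 | step 11 | 1-[2-hydroxy-4-(triisopropylsilyloxy)phenyl]ethanone | CC(=O)c1ccc(O[Si](C(C)C)(C(C)C)C(C)C)cc1O
F3 | step 11 | (E)-3-(dimethylamino)-1-[2-hydroxy-4-(triisopropylsilyloxy)phenyl]prop-2-en-1-one | CN(C)/C=C/C(=O)c1ccc(O[Si](C(C)C)(C(C)C)C(C)C)cc1O
F4 | step 11 | 3-iodo-7-(triisopropylsilyloxy)-4H-chromen-4-one | O=c1c(I)coc2cc(O[Si](C(C)C)(C(C)C)C(C)C)ccc12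
F5 | step 3 | 2,3-dimethoxyphenol | COc1cccc(O)c1OC
F6 | step 3 | (2,3-dimethoxyphenoxy)triisopropylsilane | COc1cccc(O[Si](C(C)C)(C(C)C)C(C)C)c1OC
F7 | step 3 | [2,3-dimethoxy-4-(triisopropylsilyloxy)phenyl]lithium | [Li]c1ccc(O[Si](C(C)C)(C(C)C)C(C)C)c(OC)c1OC
F8 | step 3 | (4-bromo-2,3-dimethoxyphenoxy)triisopropylsilane | Brc1ccc(O[Si](C(C)C)(C(C)C)C(C)C)c(OC)c1OC
F9 | step 3 | methyl 2-[2,3-dimethoxy-4-(triisopropylsilyloxy)phenyl]-2-methylpropanoate | COC(=O)C(C)(C)c1ccc(O[Si](C(C)C)(C(C)C)C(C)C)c(OC)c1OC
F10 | step 3 | 2-[2,3-dimethoxy-4-(triisopropylsilyloxy)phenyl]-2-methylpropanal | O=CC(C)(C)c1ccc(O[Si](C(C)C)(C(C)C)C(C)C)c(OC)c1OC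
F11 | step 12 | lithium 3-(ring B aryl)-7-(triisopropylsilyloxy)-2H-chromen-4-olate | [Li]OC1=C(c2cc(C(C)(C)C=C)c(OC)c(OC)c2O[Si](C(C)C)(C(C)C)C(C)C)COc2cc(O[Si](C(C)C)(C(C)C)C(C)C)ccc21
F12 | step 12 | allyl 3-(ring B aryl)-7-(triisopropylsilyloxy)-2H-chromen-4-yl carbonate | C=CCOC(=O)OC1=C(c2cc(C(C)(C)C=C)c(OC)c(OC)c2O[Si](C(C)C)(C(C)C)C(C)C)COc2cc(O[Si](C(C)C)(C(C)C)C(C)C)ccc21
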